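Compound numbers used throughout: 1 daidzein, 2 its bis-silyl ether, 3 the 4'-mono-silyl ether, 4 the iminium salt, 5 and 6 the mono- and bis-aminomethyl phenols, 7 the boronic acid, 8–10 the transient species of the key step, 11 its product, 12 the target.

## The problem

Compound 12 is an isoflavone in which benzo ring A (C4a, C5 to C8, C8a) is fused to pyranone ring C (O1, C2=C3, C4=O) and C3 carries the 4-hydroxyphenyl ring B. It has no stereocenter, so nothing has to be controlled in space and no center could direct another; the task is one of regiochemistry and chemoselectivity. The whole ring system with both oxygens is available as daidzein (1). What separates 1 from 12 is two 3-methylbut-2-enyl chains (C1'' to C5'', C1'' benzylic) on C6 and C8, on either side of the C7 hydroxyl. Joining these chains to ring A directly is unreliable: the C7 phenoxide reacts at oxygen as well as carbon, C8 is far more nucleophilic than C6, a prenyl electrophile or prenyl metal can bond through C1'' or C3'', and the phenol of ring B competes. The product is fragile: each chain lies ortho to a free phenol and closes to a 2,2-dimethylchroman under Brønsted or Lewis acid, the trisubstituted alkenes do not survive hydrogenation, and C2 of ring C is open to ring-opening attack by hydroxide, alkoxide or amines. The two phenols must be told apart, which is possible because the C7 hydroxyl is conjugated with the C4 carbonyl through ring A and is the more acidic one. The enabling feature is that the C7 hydroxyl has a CH2 group (C1'' of each chain) on both ortho carbons, and each CH2 is the exocyclic carbon of an ortho-quinone methide of ring A (C7=O with C8=C1'' or with C6=C1''). Each C1''–C2'' bond can therefore be made by conjugate addition of a 2-methylprop-1-enyl group, and the quinone methide precursors, aminomethyl groups, go only to the ortho positions of a phenol.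

## Retrosynthesis

**O–Si at C4' (12 from 11).** The last disconnection cuts no skeletal bond: 12 is the desilylation product of the triisopropylsilyl ether 11. Ring B is kept masked so that only one phenol directs aminomethylation and binds boron. A silyl ether is preferred to an acetal or benzyl ether because fluoride is neither an acid nor hydrogen, so it leaves two ortho-prenyl phenol units alone. The forward reaction only has to be kept near neutral.

**C1''–C2'', twice (11 from 6 and 7).** Both bonds between the benzylic CH2 and the alkenyl CH are cut, leading to bis-aminomethyl phenol 6 and two equivalents of boronic acid 7. Two neighbouring cuts were weighed: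
- Cutting C6–C1'' and C8–C1'' calls for a prenyl electrophile or prenyl metal, with the O/C, C8/C6 and C1''/C3'' ambiguities described above.
- Cutting C2''=C3'' (olefin metathesis) presupposes two allyl groups, each from its own high-temperature sigmatropic shift.

With the C1''–C2'' cut, C1'' is already attached to the ring and the nucleophile bonds through its boron-bearing carbon, so only the linear chain can result. Precursor 6 is much simpler: it has no alkene and is one step from a protected daidzein, and 7 is bought. The forward reaction must generate two quinone methides in turn (8, then 10 from mono-adduct 9) and capture each faster than it self-condenses, without acid or metal.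

**C8–C1'' and C6–C1'' as aryl–CH2N bonds (6 from 3 and 4).** The two aminomethyl groups are removed to give phenol 3 and two equivalents of iminium salt 4, by way of mono-adduct 5. This cut is preferred to formylation or halomethylation because the phenol Mannich reaction is ortho-specific, needs no oxidation-state change afterwards and delivers the leaving group for the key step directly. The para position of the C7 oxygen is the ring-fusion carbon C4a, so C8 and C6 are the only sites. The forward reaction must push the second substitution onto the less nucleophilic C6.

**Telling the phenols apart (3 from 2 from 1).** Phenol 3 is the 4'-silyl ether of daidzein 1. It is reached by silylating both hydroxyls (2) and removing the C7 silyl group, whose aryloxide is the better leaving group. This is chosen over direct mono-silylation because electrophiles go to the more acidic C7 hydroxyl first, which is the wrong one. The forward reaction requires a rate difference between two aryl silyl ethers, which the conjugation of O7 with C4=O provides.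

## Roads not taken

**Alternative 1:** aldol aromatization of a dioxinone-masked chain.
- Cut: through ring A at C4a–C5, leading to open-chain keto-dioxinone A2. In A2, C5 is an aldehyde masked as its dimethyl acetal, C7 is a ketone, and C6 and C8 are sp3 carbons that already carry the prenyl groups.
- Forward step: mild acid frees the aldehyde, a tertiary amine base induces aldol condensation of the dioxinone α-carbon (C4a) with C5, and dehydration and enolization give benzodioxinone A1.
- Merits: both chains are placed before ring A exists, so C6 versus C8 never arises; the aromatization is mild; the dioxinone is a masked salicylate ready for extension.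
- Weak points: A2 needs a multistep assembly of a doubly prenylated 1,3-dicarbonyl chain. Its acetal must be opened by acid next to two trisubstituted alkenes. After A1, C4 as a benzyl ketone, C2, and all of ring B and ring C still have to be built with the C7 hydroxyl protected.
- Comparison: in regiochemical certainty at C6 this road is better than the chosen plan, which depends on C6 accepting an aminomethyl group. The chosen plan sets against it five steps from 1 and no need to rebuild rings that 1 already has.

**Alternative 2:** vinylketene–silyloxyalkyne benzannulation.
- Cut: ring A is divided into a four-carbon unit (C4a, C5, C6, C7) from diazo enone A4 and a two-carbon unit (C8, C8a) from silyloxyalkyne A5.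
- Forward step: irradiation of A4 brings about Wolff rearrangement to a vinylketene. Its [2+2] addition to A5 forms C7–C8 and C4a–C8a. The cyclobutenone opens and the dienylketene closes (C6–C7), giving phenol A3 after tautomerization.
- Merits: convergent; one step gives a fully substituted ring A with the chains placed by fragment connectivity and the two oxygens already differentiated (free C7 hydroxyl, silylated O1). In this it is better than the chosen plan.
- Weak points: A4 is a diazo ketone with a doubly activated CH2 between two alkenes and is prone to isomerization. A5 is a sensitive ynol ether needing its own preparation. The decisive problem comes after A3: C4a must be acylated with an arylacetyl unit, which requires Friedel–Crafts or related acidic conditions on a phenol with two ortho-prenyl groups and invites chroman formation. O1 must then be freed and C2 inserted.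
- Comparison: this road is longer, and its difficulty lies after the key step. The chosen plan never exposes a prenyl group to acid.

**Alternative 3:** twofold Stille prenylation.
- Cut: C6–C1'' and C8–C1''. Dibromide A7 is coupled twice with stannane A8 under Pd(PPh3)4 (zerovalent palladium) to give bis-acetal A6.
- Merits: the most conventional answer, using a heavily used reaction class with the ring positions fixed by the bromines. On paper the sequence from 1 (dibromination, acetal formation, coupling, deprotection) is as short as the chosen plan or a step shorter, so on step count and familiarity this road is as good or better.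
- Weak points: bromination of 1 must avoid the positions ortho to the ring B hydroxyl, so a differentiation of the phenols is needed here too. Both C–Br bonds are flanked by oxygen substituents, C8 on both sides, which slows coupling and favours reduction. The allyl group can be delivered through C3'' as well as C1'', and two couplings multiply any such leakage. The two acetals are removed with acid next to the prenyl groups. Tin is used in stoichiometric amount.
- Comparison: the chosen plan sets against this guaranteed linear chains, a fluoride deprotection and no tin. It pays with a less common C–C bond formation and with reliance on the C6 Mannich step.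

Key step: step 4

Assumption: the C8 arm of 6 is taken to ionize before the C6 arm, because quinone methide 8 keeps the C4a=C8a double bond of ring C. The reverse order would pass through isomeric intermediates to the same product 11.

## Route

Step 1
Reactants: 1 daidzein (7-hydroxy-3-(4-hydroxyphenyl)chromen-4-one)
Product: 2 7-(triisopropylsilyloxy)-3-[4-(triisopropylsilyloxy)phenyl]chromen-4-one
Conditions: TIPSCl (2.5 equiv), imidazole (5 equiv), DMF, 23 °C
Reagents that add atoms: chlorotriisopropylsilane, CC(C)[Si](Cl)(C(C)C)C(C)C
Why: Standard imidazole-promoted silylation of phenols; both hydroxyls are unhindered and nothing else in 1 reacts with a silyl chloride.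

Step 2
Reactants: 2 7-(triisopropylsilyloxy)-3-[4-(triisopropylsilyloxy)phenyl]chromen-4-one
Product: 3 7-hydroxy-3-[4-(triisopropylsilyloxy)phenyl]chromen-4-one
Conditions: K2CO3 (1.0 equiv), MeOH–THF (1:1), 0 °C; aq. NH4Cl
Reagents that add atoms: none
Why: Base-mediated methanolysis of an aryl silyl ether follows the leaving-group ability of the aryloxide; O7 is conjugated with the C4 carbonyl (a vinylogous acid), so its silyl ether should be cleaved first while the ordinary aryl silyl ether on ring B stays, and the phenoxide formed protects ring C from methoxide.

Step 3
Reactants: 3 7-hydroxy-3-[4-(triisopropylsilyloxy)phenyl]chromen-4-one; 4 dimethylmethyleneiminium iodide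
Product: 6 6,8-bis[(dimethylamino)methyl]-7-hydroxy-3-[4-(triisopropylsilyloxy)phenyl]chromen-4-one, via 8-aminomethyl phenol 5 (not isolated)
Conditions: 4 (3.0 equiv), K2CO3 (3.0 equiv), MeCN, 23 → 60 °C
Reagents that add atoms: none
Why: Phenol Mannich reaction (ortho-aminomethylation) with a preformed iminium salt; the C7 phenoxide should react through C8 first to give 5 and then through C6, the only other ortho carbon, since the para carbon is the ring-fusion atom C4a. Attack at oxygen is reversible, and the silyl ether on ring B is not nucleophilic enough to compete.

Step 4
Reactants: 6 6,8-bis[(dimethylamino)methyl]-7-hydroxy-3-[4-(triisopropylsilyloxy)phenyl]chromen-4-one; 7 2-methylprop-1-enylboronic acid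
Product: 11 7-hydroxy-6,8-bis(3-methylbut-2-enyl)-3-[4-(triisopropylsilyloxy)phenyl]chromen-4-one, via C8 quinone methide 8 (not isolated), via 8-prenyl aminomethyl phenol 9 (not isolated), via C6 quinone methide 10 (not isolated)
Conditions: 7 (5 equiv), 1,4-dioxane, 100 °C, argon, slow addition of 6; aq. NH4Cl
Reagents that add atoms: none
Why: Each ortho-hydroxybenzylamine arm transfers the phenolic proton to nitrogen and loses dimethylamine, helped by the boronic acid, which engages the phenol oxygen and the amine, to give an ortho-quinone methide, first 8 at C8 and later 10 at C6. Boron bound at the quinone methide oxygen as a tetracoordinate boronate passes its 2-methylprop-1-enyl group, through the boron-bearing carbon, to the exocyclic methylene in a six-membered transition state, which forms C1''–C2'' and restores aromatic ring A (9, then 11 after O–B hydrolysis at work-up). The closest known reaction type is the 1,4-addition of alkenylboronic acids and boronates to ortho-quinone methides formed in situ from ortho-hydroxybenzyl amines, ethers or alcohols, a Petasis-type boronate transfer, here run twice on one phenol. No ring is closed and no stereocenter is formed, and C3'' bears two identical methyl groups, so no alkene geometry arises. The step needs capture to outrun self-condensation of 8 and 10, which slow addition of 6 into excess 7 and intramolecular delivery from oxygen-bound boron should secure. It needs the chain to be linear, which is certain because C1'' already sits on C6 and C8 and boron transfers only its ipso carbon, so neither O-prenyl nor 1,1-dimethylallyl isomers can form. The vinylogous ester of ring C is a poor acceptor for a neutral boronic acid, the excess boronic acid holds the liberated amine away from C2, and no acid or metal is present that could cyclize the new prenyl groups onto O7.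

Step 5
Reactants: 11 7-hydroxy-6,8-bis(3-methylbut-2-enyl)-3-[4-(triisopropylsilyloxy)phenyl]chromen-4-one
Product: 12 7-hydroxy-3-(4-hydroxyphenyl)-6,8-bis(3-methylbut-2-enyl)chromen-4-one
Conditions: TBAF (1.2 equiv), AcOH (1.2 equiv), THF, 0 °C
Reagents that add atoms: none
Why: Fluoride cleavage of an aryl triisopropylsilyl ether; buffering with acetic acid keeps the medium near neutral, so neither the acid-sensitive ortho-prenyl phenol nor the base-sensitive ring C is put at risk.

## Compound list

1 | daidzein, 7-hydroxy-3-(4-hydroxyphenyl)chromen-4-one | O=c1c(-c2ccc(O)cc2)coc2cc(O)ccc12 | starting material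
2 | 7-(triisopropylsilyloxy)-3-[4-(triisopropylsilyloxy)phenyl]chromen-4-one | CC(C)[Si](Oc1ccc(-c2coc3cc(O[Si](C(C)C)(C(C)C)C(C)C)ccc3c2=O)cc1)(C(C)C)C(C)C | intermediate
3 | 7-hydroxy-3-[4-(triisopropylsilyloxy)phenyl]chromen-4-one | CC(C)[Si](Oc1ccc(-c2coc3cc(O)ccc3c2=O)cc1)(C(C)C)C(C)C | intermediate
4 | dimethylmethyleneiminium iodide | C=[N+](C)C.[I-] | starting material
5 | 8-[(dimethylamino)methyl]-7-hydroxy-3-[4-(triisopropylsilyloxy)phenyl]chromen-4-one | CN(C)Cc1c(O)ccc2c(=O)c(-c3ccc(O[Si](C(C)C)(C(C)C)C(C)C)cc3)coc12 | intermediate (not isolated)
6 | 6,8-bis[(dimethylamino)methyl]-7-hydroxy-3-[4-(triisopropylsilyloxy)phenyl]chromen-4-one | CN(C)Cc1cc2c(=O)c(-c3ccc(O[Si](C(C)C)(C(C)C)C(C)C)cc3)coc2c(CN(C)C)c1O | intermediate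
7 | 2-methylprop-1-enylboronic acid | CC(C)=CB(O)O | starting material
8 | 6-[(dimethylamino)methyl]-8-methylidene-3-[4-(triisopropylsilyloxy)phenyl]chromene-4,7-dione | C=C1C(=O)C(CN(C)C)=CC2=C1OC=C(c1ccc(O[Si](C(C)C)(C(C)C)C(C)C)cc1)C2=O | intermediate (not isolated)
9 | 6-[(dimethylamino)methyl]-7-hydroxy-8-(3-methylbut-2-enyl)-3-[4-(triisopropylsilyloxy)phenyl]chromen-4-one | CN(C)Cc1cc2c(=O)c(-c3ccc(O[Si](C(C)C)(C(C)C)C(C)C)cc3)coc2c(CC=C(C)C)c1O | intermediate (not isolated)
10 | 6-methylidene-8-(3-methylbut-2-enyl)-3-[4-(triisopropylsilyloxy)phenyl]chromene-4,7-dione | C=C1C=C2C(=O)C(c3ccc(O[Si](C(C)C)(C(C)C)C(C)C)cc3)=COC2=C(CC=C(C)C)C1=O | intermediate (not isolated)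
11 | 7-hydroxy-6,8-bis(3-methylbut-2-enyl)-3-[4-(triisopropylsilyloxy)phenyl]chromen-4-one | CC(C)=CCc1cc2c(=O)c(-c3ccc(O[Si](C(C)C)(C(C)C)C(C)C)cc3)coc2c(CC=C(C)C)c1O | intermediate
12 | 7-hydroxy-3-(4-hydroxyphenyl)-6,8-bis(3-methylbut-2-enyl)chromen-4-one | CC(C)=CCc1cc2c(=O)c(-c3ccc(O)cc3)coc2c(CC=C(C)C)c1O | target

## Step count and risks

Total: 5 steps. Longest linear sequence: 5 steps, from 1 to 12; 4 and 7 are bought.

**Step 4 (key step).**
- What may go wrong: self-condensation of the quinone methides (hetero-Diels–Alder dimerization or addition of a product phenol) could outrun the bimolecular boron capture. The second ionization, at C6, may stall because its quinone methide gives up the C4a=C8a conjugation of ring C. Protodeboronation of 7 at 100 °C and amine attack at C2 are lesser risks.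
- Fallback: set out from 3 and return at 11, by Claisen rearrangement and olefin metathesis. O-Allylation of 3 (allyl bromide, K2CO3, acetone) gives the 7-allyl ether F1. Heating in N,N-diethylaniline moves the allyl group to C8 to give the 8-allyl phenol F2. A second O-allylation gives the 8-allyl 7-allyl ether F3. A second Claisen rearrangement, now possible only toward C6, gives the 6,8-diallyl phenol F4. Twofold cross-metathesis with 2-methylbut-2-ene and the second-generation Grubbs catalyst converts both allyl groups into prenyl groups and gives 11.

**Step 3.**
- What may go wrong: the reaction may stall after the first aminomethylation, because C6 is the less nucleophilic ortho carbon of ring A. On forcing, the C8 amine of 5 may be lost through quinone methide formation.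
- Fallback: set out from 5 and return at 9, installing the chains one at a time. 5 is made and isolated from 3 with one equivalent of 4 at 23 °C. Heating 5 with 7 under the conditions of step 4 should give, through the C8 quinone methide F5, the 8-prenyl phenol F6. F6 has only C6 free and no labile group, so it can be aminomethylated with 4 under more forcing conditions to give 9, which is isolated here. 9 then goes on to 11 under the conditions of step 4.

**Step 2.**
- What may go wrong: loss of selectivity, with cleavage of both silyl ethers back toward 1. Alternatively, sluggish cleavage of the hindered silyl group may tempt stronger conditions under which methoxide attacks C2 of ring C.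
- Fallback: set out from 1 and return at 3, with orthogonal protection in place of selective cleavage. Alkylation of 1 with one equivalent of benzyl bromide and K2CO3 in DMF goes to the more acidic C7 hydroxyl and gives the 7-benzyl ether F7. Silylation as in step 1 gives the benzyl silyl ether F8. Hydrogenolysis (H2, Pd/C, EtOAc), done before any alkene is present, gives 3.

Further compounds
F1 | step 4 | 7-(prop-2-enoxy)-3-[4-(triisopropylsilyloxy)phenyl]chromen-4-one | C=CCOc1ccc2c(=O)c(-c3ccc(O[Si](C(C)C)(C(C)C)C(C)C)cc3)coc2c1
F2 | step 4 | 7-hydroxy-8-(prop-2-enyl)-3-[4-(triisopropylsilyloxy)phenyl]chromen-4-one | C=CCc1c(O)ccc2c(=O)c(-c3ccc(O[Si](C(C)C)(C(C)C)C(C)C)cc3)coc12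
F3 | step 4 | 7-(prop-2-enoxy)-8-(prop-2-enyl)-3-[4-(triisopropylsilyloxy)phenyl]chromen-4-one | C=CCOc1ccc2c(=O)c(-c3ccc(O[Si](C(C)C)(C(C)C)C(C)C)cc3)coc2c1CC=C
F4 | step 4 | 7-hydroxy-6,8-bis(prop-2-enyl)-3-[4-(triisopropylsilyloxy)phenyl]chromen-4-one | C=CCc1cc2c(=O)c(-c3ccc(O[Si](C(C)C)(C(C)C)C(C)C)cc3)coc2c(CC=C)c1O
F5 | step 3 | 8-methylidene-3-[4-(triisopropylsilyloxy)phenyl]chromene-4,7-dione | C=C1C(=O)C=CC2=C1OC=C(c1ccc(O[Si](C(C)C)(C(C)C)C(C)C)cc1)C2=O
F6 | step 3 | 7-hydroxy-8-(3-methylbut-2-enyl)-3-[4-(triisopropylsilyloxy)phenyl]chromen-4-one | CC(C)=CCc1c(O)ccc2c(=O)c(-c3ccc(O[Si](C(C)C)(C(C)C)C(C)C)cc3)coc12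
F7 | step 2 | 7-benzyloxy-3-(4-hydroxyphenyl)chromen-4-one | O=c1c(-c2ccc(O)cc2)coc2cc(OCc3ccccc3)ccc12
F8 | step 2 | 7-benzyloxy-3-[4-(triisopropylsilyloxy)phenyl]chromen-4-one | CC(C)[Si](Oc1ccc(-c2coc3cc(OCc4ccccc4)ccc3c2=O)cc1)(C(C)C)C(C)C
A1 | alternative 1 | 7-hydroxy-2,2-dimethyl-6,8-bis(3-methylbut-2-enyl)-1,3-benzodioxin-4-one | CC(C)=CCc1cc2C(=O)OC(C)(C)Oc2c(CC=C(C)C)c1O
A2 | alternative 1 | 6-[7-(dimethoxymethyl)-2,10-dimethyl-6-oxoundeca-2,9-dien-5-yl]-2,2-dimethyl-1,3-dioxin-4-one (mixture of diastereomers) | CC(C)=CCC(C(=O)C(CC=C(C)C)C(OC)OC)C1=CC(=O)OC(C)(C)O1
A3 | alternative 2 | 2,6-bis(3-methylbut-2-enyl)-3-(triisopropylsilyloxy)phenol | CC(C)=CCc1ccc(O[Si](C(C)C)(C(C)C)C(C)C)c(CC=C(C)C)c1O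
A4 | alternative 2 | (3E)-1-diazo-7-methylocta-3,6-dien-2-one | CC(C)=CC/C=C/C(=O)C=[N+]=[N-]
A5 | alternative 2 | triisopropyl(5-methylhex-4-en-1-ynoxy)silane | CC(C)=CCC#CO[Si](C(C)C)(C(C)C)C(C)C
A6 | alternative 3 | 7-(methoxymethoxy)-3-[4-(methoxymethoxy)phenyl]-6,8-bis(3-methylbut-2-enyl)chromen-4-one | CC(C)=CCc1cc2c(=O)c(-c3ccc(OCOC)cc3)coc2c(CC=C(C)C)c1OCOC
A7 | alternative 3 | 6,8-dibromo-7-(methoxymethoxy)-3-[4-(methoxymethoxy)phenyl]chromen-4-one | COCOc1ccc(-c2coc3c(Br)c(OCOC)c(Br)cc3c2=O)cc1
A8 | alternative 3 | tributyl(3-methylbut-2-enyl)stannane | CC(C)=CC[Sn](CCCC)(CCCC)CCCC
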